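**Retrosynthetic overview**
- The target comes from its tris-MOM ether by mild acid methanolysis (last step).
- The pyran ring is formed last, by prenal condensation and oxa-6π closure on a 2,6-dihydroxy-4-(MOM-oxy)benzophenone. The capped para oxygen forces the angular 8-aroyl chromene.
- Key step: the phloroglucinol ring is not acylated (no Friedel–Crafts, no aryl-metal addition). It is built de novo around the ketone by a biomimetic pyrone-to-benzene ring transformation (lactone opening, then intramolecular Claisen) of a 6-aroylmethyl-4-(MOM-oxy)-2-pyrone.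
- That keto-pyrone comes from lateral lithiation of O-MOM triacetic acid lactone and acylation with methyl 3,5-bis(MOM-oxy)-2-prenylbenzoate.
- The ester comes from methyl 3,5-dihydroxybenzoate (MOM protection, C-2 bromination, Stille prenylation). Ring order: ring A purchased, ring B built in step 6, pyran ring in step 7.

Assumption: the target has no stereocentre and no stereogenic double bond (it is achiral), so "single enantiomer" needs no stereocontrol; the SMILES is taken as drawn.

**Step 1**
Reactants: 1 methyl 3,5-dihydroxybenzoate; 2 chloromethyl methyl ether (MOMCl)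
Product: 3 methyl 3,5-bis(methoxymethoxy)benzoate
Conditions: MOMCl (3 equiv), i-Pr2NEt (4 equiv), CH2Cl2, 0 °C to rt
Reagents that add atoms: chloromethyl methyl ether (2), COCCl
Why: O-alkylation of both phenols (MOM acetal protection) under amine base leaves the methyl ester untouched.

**Step 2**
Reactants: 3 methyl 3,5-bis(methoxymethoxy)benzoate; 4 N-bromosuccinimide
Product: 5 methyl 2-bromo-3,5-bis(methoxymethoxy)benzoate
Conditions: NBS (1.05 equiv), MeCN, 0 °C to rt, dark
Reagents that add atoms: N-bromosuccinimide (4), O=C1CCC(=O)N1Br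
Why: Electrophilic aromatic bromination goes to C-2 (para to one MOM ether, ortho to the other) because C-4 is buttressed between both ethers, as in the dimethyl ether series, and the neutral medium spares the acetals.

**Step 3**
Reactants: 5 methyl 2-bromo-3,5-bis(methoxymethoxy)benzoate; 6 tributyl(3-methylbut-2-en-1-yl)stannane
Product: 7 methyl 3,5-bis(methoxymethoxy)-2-(3-methylbut-2-en-1-yl)benzoate
Conditions: 6 (1.3 equiv), Pd2(dba)3 (2.5 mol%), P(t-Bu)3·HBF4 (10 mol%), CsF (2.2 equiv), 1,4-dioxane, 90 °C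
Reagents that add atoms: tributyl(3-methylbut-2-en-1-yl)stannane (6), CCCC[Sn](CCCC)(CCCC)CC=C(C)C
Why: Stille cross-coupling in which the allyl-palladium intermediate equilibrates (η1–η3–η1) and reductively eliminates at the unhindered primary terminus to give the linear prenyl arene, with ester and MOM ethers inert.

**Step 4**
Reactants: 8 4-hydroxy-6-methyl-2H-pyran-2-one (triacetic acid lactone); 2 chloromethyl methyl ether
Product: 9 4-(methoxymethoxy)-6-methyl-2H-pyran-2-one
Conditions: MOMCl (1.2 equiv), i-Pr2NEt (1.5 equiv), CH2Cl2, 0 °C to rt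
Reagents that add atoms: chloromethyl methyl ether (2), COCCl
Why: O-alkylation of the vinylogous acid at O-4, the usual site for hard electrophiles, gives the 4-alkoxy-2-pyrone.

**Step 5**
Reactants: 7 methyl 3,5-bis(methoxymethoxy)-2-(3-methylbut-2-en-1-yl)benzoate; 9 4-(methoxymethoxy)-6-methyl-2H-pyran-2-one
Product: 11 6-{2-[3,5-bis(methoxymethoxy)-2-(3-methylbut-2-en-1-yl)phenyl]-2-oxoethyl}-4-(methoxymethoxy)-2H-pyran-2-one, via lithiated pyrone 10 (not isolated)
Conditions: 9 (2.2 equiv), LiHMDS (2.3 equiv), THF, −78 °C; then 7 (1.0 equiv), −78 to −20 °C; AcOH quench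
Reagents that add atoms: none
Why: Lateral (vinylogous) lithiation of the 6-methyl group followed by Claisen-type C-acylation with the non-enolisable aryl ester; the more acidic product is deprotonated at once by the second equivalent of 10, which prevents over-addition.

**Step 6 (key step)**
Reactants: 11 6-{2-[3,5-bis(methoxymethoxy)-2-(3-methylbut-2-en-1-yl)phenyl]-2-oxoethyl}-4-(methoxymethoxy)-2H-pyran-2-one
Product: 13 [3,5-bis(methoxymethoxy)-2-(3-methylbut-2-en-1-yl)phenyl][2,6-dihydroxy-4-(methoxymethoxy)phenyl]methanone, via ring-opened methyl ester 12 (not isolated)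
Conditions: Mg(OMe)2 (4 equiv, 7% in MeOH), MeOH, 65 °C; cold 0.5 M HCl work-up
Reagents that add atoms: none
Why: Biomimetic pyrone-to-phloroglucinol ring transformation (precedented for 6-phenacyl-4-hydroxy-2-pyrone, and C-2 opening of 4-alkoxy-2-pyrones by magnesium methoxide is established): methoxide opens the lactone to the Mg-chelated triketide ester 12, whose C-6 carbanion closes onto the ester in an intramolecular Claisen (Dieckmann) condensation and aromatises, while the enol ether blocks the aldol mode and ends up para to the ketone between two free, equivalent ortho hydroxyls.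

**Step 7**
Reactants: 13 [3,5-bis(methoxymethoxy)-2-(3-methylbut-2-en-1-yl)phenyl][2,6-dihydroxy-4-(methoxymethoxy)phenyl]methanone; 14 3-methylbut-2-enal
Product: 16 [3,5-bis(methoxymethoxy)-2-(3-methylbut-2-en-1-yl)phenyl][7-hydroxy-5-(methoxymethoxy)-2,2-dimethyl-2H-chromen-8-yl]methanone, via ortho-quinone methide 15 (not isolated)
Conditions: 14 (1.5 equiv), ethylenediammonium diacetate (20 mol%), PhMe, 110 °C
Reagents that add atoms: 3-methylbut-2-enal (14), CC(C)=CC=O
Why: Amine-catalysed Knoevenagel-type condensation at the ring carbon gives the 1-oxatriene 15, which closes by oxa-6π electrocyclisation; since the para oxygen is capped and the two free hydroxyls are equivalent, only the angular 8-aroyl chromene can form.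

**Step 8**
Reactants: 16 [3,5-bis(methoxymethoxy)-2-(3-methylbut-2-en-1-yl)phenyl][7-hydroxy-5-(methoxymethoxy)-2,2-dimethyl-2H-chromen-8-yl]methanone
Product: 17 [3,5-dihydroxy-2-(3-methylbut-2-en-1-yl)phenyl](5,7-dihydroxy-2,2-dimethyl-2H-chromen-8-yl)methanone (target)
Conditions: HCl (1.25 M in MeOH), 0 °C to rt, stop at full conversion
Reagents that add atoms: none
Why: Acid-catalysed acetal methanolysis removes all three MOM groups under conditions mild enough to spare the prenyl alkene and the 2,2-dimethylchromene, as in prenylated chalcone work.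

**Compound list**
1 | methyl 3,5-dihydroxybenzoate | COC(=O)c1cc(O)cc(O)c1 | starting material
2 | chloromethyl methyl ether | COCCl | starting material
3 | methyl 3,5-bis(methoxymethoxy)benzoate | COC(=O)c1cc(OCOC)cc(OCOC)c1 | intermediate
4 | N-bromosuccinimide | O=C1CCC(=O)N1Br | starting material
5 | methyl 2-bromo-3,5-bis(methoxymethoxy)benzoate | COC(=O)c1cc(OCOC)cc(OCOC)c1Br | intermediate
6 | tributyl(3-methylbut-2-en-1-yl)stannane | CCCC[Sn](CCCC)(CCCC)CC=C(C)C | starting material
7 | methyl 3,5-bis(methoxymethoxy)-2-(3-methylbut-2-en-1-yl)benzoate | COC(=O)c1cc(OCOC)cc(OCOC)c1CC=C(C)C | intermediate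
8 | 4-hydroxy-6-methyl-2H-pyran-2-one (triacetic acid lactone) | CC1=CC(O)=CC(=O)O1 | starting material
9 | 4-(methoxymethoxy)-6-methyl-2H-pyran-2-one | CC1=CC(OCOC)=CC(=O)O1 | intermediate
10 | [4-(methoxymethoxy)-2-oxo-2H-pyran-6-yl]methyllithium (lithiated pyrone, formed in situ) | [Li]CC1=CC(OCOC)=CC(=O)O1 | intermediate
11 | 6-{2-[3,5-bis(methoxymethoxy)-2-(3-methylbut-2-en-1-yl)phenyl]-2-oxoethyl}-4-(methoxymethoxy)-2H-pyran-2-one | O=C(CC1=CC(OCOC)=CC(=O)O1)c1cc(OCOC)cc(OCOC)c1CC=C(C)C | intermediate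
12 | methyl (2E)-7-[3,5-bis(methoxymethoxy)-2-(3-methylbut-2-en-1-yl)phenyl]-3-(methoxymethoxy)-5,7-dioxohept-2-enoate (ring-opened methyl ester, formed in situ as Mg enolate) | COC(=O)/C=C(\CC(=O)CC(=O)c1cc(OCOC)cc(OCOC)c1CC=C(C)C)OCOC | intermediate
13 | [3,5-bis(methoxymethoxy)-2-(3-methylbut-2-en-1-yl)phenyl][2,6-dihydroxy-4-(methoxymethoxy)phenyl]methanone | CC(C)=CCc1c(OCOC)cc(OCOC)cc1C(=O)c1c(O)cc(OCOC)cc1O | intermediate
14 | 3-methylbut-2-enal | CC(C)=CC=O | starting material
15 | (6Z)-2-[3,5-bis(methoxymethoxy)-2-(3-methylbut-2-en-1-yl)benzoyl]-3-hydroxy-5-(methoxymethoxy)-6-(3-methylbut-2-en-1-ylidene)cyclohexa-2,4-dien-1-one (ortho-quinone methide, formed in situ) | CC(C)=C/C=C1\C(=O)C(C(=O)c2cc(OCOC)cc(OCOC)c2CC=C(C)C)=C(O)C=C1OCOC | intermediate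
16 | [3,5-bis(methoxymethoxy)-2-(3-methylbut-2-en-1-yl)phenyl][7-hydroxy-5-(methoxymethoxy)-2,2-dimethyl-2H-chromen-8-yl]methanone | CC(C)=CCc1c(OCOC)cc(OCOC)cc1C(=O)c1c(O)cc(OCOC)c2c1OC(C)(C)C=C2 | intermediate
17 | [3,5-dihydroxy-2-(3-methylbut-2-en-1-yl)phenyl](5,7-dihydroxy-2,2-dimethyl-2H-chromen-8-yl)methanone | CC(C)=CCc1c(O)cc(O)cc1C(=O)c1c(O)cc(O)c2c1OC(C)(C)C=C2 | target

**Totals**
Total step count: 8. Longest linear sequence: 7 (steps 1, 2, 3, 5, 6, 7, 8 from compound 1); step 4 is a one-step side branch.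

**Three steps most likely to fail**

Step 6 (ring transformation, the bold step). The 4-MOM-oxy substrate itself is unprecedented. The specific dangers are methoxide exchanging or cleaving the vinylogous MOM acetal (giving a 4-OMe or free 4-OH product), and γ-pyrone formation from 12. The fallback sets out from 7 and 8 and comes back at 13. Triacetic acid lactone 8 is doubly deprotonated (LDA, 2.2 equiv per 8, THF, −78 to 0 °C) to lithium 6-(lithiomethyl)-2-oxo-2H-pyran-4-olate F4. F4 (2.5 equiv) is acylated by ester 7 to give 6-{2-[3,5-bis(methoxymethoxy)-2-(3-methylbut-2-en-1-yl)phenyl]-2-oxoethyl}-4-hydroxy-2H-pyran-2-one F5. As its 4-oxido anion this pyrone carries no enol ether to exchange, and Mg(OMe)2 in refluxing MeOH (the directly precedented phenacyl case) opens it to methyl 7-[3,5-bis(methoxymethoxy)-2-(3-methylbut-2-en-1-yl)phenyl]-3,5,7-trioxoheptanoate F6. F6 closes in the Claisen mode to [3,5-bis(methoxymethoxy)-2-(3-methylbut-2-en-1-yl)phenyl](2,4,6-trihydroxyphenyl)methanone F7. The para hydroxyl of F7, the most acidic and the only one not chelated to the ketone, is then mono-protected (MOMCl 2, 1.05 equiv, i-Pr2NEt, CH2Cl2, −20 °C) to rejoin the route at 13. Any 4-OH material formed by MOM loss in the main step 6 is this same F7 and can be recycled the same way.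

Step 5 (acylation of a stabilised anion by an ortho-substituted methyl ester). The likely failure is low conversion. The fallback sets out from 7 and comes back at 11, swapping the ester for an aldehyde electrophile. Ester 7 is reduced with DIBAL-H (CH2Cl2, −78 to 0 °C) to [3,5-bis(methoxymethoxy)-2-(3-methylbut-2-en-1-yl)phenyl]methanol F1. F1 is oxidised with MnO2 (CH2Cl2, rt) to 3,5-bis(methoxymethoxy)-2-(3-methylbut-2-en-1-yl)benzaldehyde F2. Lithiated pyrone 10 (from 9, LiHMDS, THF, −78 °C) adds to F2 in an aldol reaction to give racemic 6-{2-[3,5-bis(methoxymethoxy)-2-(3-methylbut-2-en-1-yl)phenyl]-2-hydroxyethyl}-4-(methoxymethoxy)-2H-pyran-2-one F3. Dess–Martin oxidation (NaHCO3, CH2Cl2) of F3 gives 11 and erases the transient carbinol centre.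

Step 8 (protic acid with an ortho-prenyl phenol and an electron-rich chromene). The dangers are chroman formation by prenyl cyclisation and MeOH addition or dimerisation at the chromene. The fallback sets out from 16 and comes back at 17 and avoids protic acid. TMSOTf with 2,2'-bipyridyl (CH2Cl2, 0 °C to rt) transfers the MOM groups to the bipyridyl and silylates every phenol oxygen, giving [3,5-bis(trimethylsilyloxy)-2-(3-methylbut-2-en-1-yl)phenyl][2,2-dimethyl-5,7-bis(trimethylsilyloxy)-2H-chromen-8-yl]methanone F8. Neutral methanolysis of F8 (MeOH, cat. K2CO3, rt) then releases 17.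

**Further compounds**
F1 | step 5 | [3,5-bis(methoxymethoxy)-2-(3-methylbut-2-en-1-yl)phenyl]methanol | OCc1cc(OCOC)cc(OCOC)c1CC=C(C)C
F2 | step 5 | 3,5-bis(methoxymethoxy)-2-(3-methylbut-2-en-1-yl)benzaldehyde | O=Cc1cc(OCOC)cc(OCOC)c1CC=C(C)C
F3 | step 5 | racemic 6-{2-[3,5-bis(methoxymethoxy)-2-(3-methylbut-2-en-1-yl)phenyl]-2-hydroxyethyl}-4-(methoxymethoxy)-2H-pyran-2-one | OC(CC1=CC(OCOC)=CC(=O)O1)c1cc(OCOC)cc(OCOC)c1CC=C(C)C
F4 | step 6 | lithium 6-(lithiomethyl)-2-oxo-2H-pyran-4-olate | [Li]CC1=CC(O[Li])=CC(=O)O1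
F5 | step 6 | 6-{2-[3,5-bis(methoxymethoxy)-2-(3-methylbut-2-en-1-yl)phenyl]-2-oxoethyl}-4-hydroxy-2H-pyran-2-one | O=C(CC1=CC(O)=CC(=O)O1)c1cc(OCOC)cc(OCOC)c1CC=C(C)C
F6 | step 6 | methyl 7-[3,5-bis(methoxymethoxy)-2-(3-methylbut-2-en-1-yl)phenyl]-3,5,7-trioxoheptanoate | COC(=O)CC(=O)CC(=O)CC(=O)c1cc(OCOC)cc(OCOC)c1CC=C(C)C
F7 | step 6 | [3,5-bis(methoxymethoxy)-2-(3-methylbut-2-en-1-yl)phenyl](2,4,6-trihydroxyphenyl)methanone | CC(C)=CCc1c(OCOC)cc(OCOC)cc1C(=O)c1c(O)cc(O)cc1O
F8 | step 8 | [3,5-bis(trimethylsilyloxy)-2-(3-methylbut-2-en-1-yl)phenyl][2,2-dimethyl-5,7-bis(trimethylsilyloxy)-2H-chromen-8-yl]methanone | CC(C)=CCc1c(O[Si](C)(C)C)cc(O[Si](C)(C)C)cc1C(=O)c1c(O[Si](C)(C)C)cc(O[Si](C)(C)C)c2c1OC(C)(C)C=C2
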